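**Retrosynthetic overview**
- Target ⇐ acetonide of its 2',3'-catechol; the ketal is hydrolysed last.
- Ring C ⇐ closure of the O1–C2 bond (C–O, loss of Me2NH), joined in one operation to C3-arylation. The partners are the o-hydroxyaryl enaminone from 2,4-dihydroxyacetophenone and a ring B aryl iodide made by lithiation/iodination next to the dioxole oxygen.
- Ring B substituents ⇐ aryl prenyl ether C–O bond (O-alkylation), aromatic Claisen shift to the only free ortho carbon (gives the 1,1-dimethylallyl group), then O-methylation of the phenol so released.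
- Ring order: rings A and B and the dioxole are bought; ring C is the only ring built (step 5); the dioxole is opened in step 6.

Assumption: the target has no stereocentre (it is achiral), so no stereocontrol is needed; 2,2-dimethyl-1,3-benzodioxol-4-ol is taken as a commercial phenol (otherwise one extra step from pyrogallol and 2,2-dimethoxypropane).

**Route**

Step 1
Reactants: 1 (2,2-dimethyl-1,3-benzodioxol-4-ol); 2 (1-bromo-3-methylbut-2-ene, prenyl bromide)
Product: 3 prenyl ether 2,2-dimethyl-4-[(3-methylbut-2-en-1-yl)oxy]-1,3-benzodioxole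
Conditions: K2CO3, acetone, reflux
Reagents that add atoms: none
Why: Williamson O-alkylation (SN2) of the phenoxide at the primary allylic carbon gives the aryl prenyl ether, and the ketal is stable to K2CO3.

Step 2
Reactants: 3 (prenyl ether)
Product: 5 methyl ether 4-methoxy-2,2-dimethyl-5-(2-methylbut-3-en-2-yl)-1,3-benzodioxole, via Claisen phenol 4 (not isolated)
Conditions: NMP, 195 °C (sealed, Ar), 1.5 h; then 25 °C, K2CO3, MeI, 45 °C
Reagents that add atoms: iodomethane (CI)
Why: Thermal aromatic Claisen rearrangement ([3,3]) moves the prenyl group with allylic inversion to C5, the only free ortho carbon, which creates the 1,1-dimethylallyl group, and phenol 4 is trapped in the same pot by Williamson methylation before it can cyclise or rearrange further.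

Step 3
Reactants: 5 (methyl ether)
Product: 7 aryl iodide 7-iodo-4-methoxy-2,2-dimethyl-5-(2-methylbut-3-en-2-yl)-1,3-benzodioxole, via aryllithium 6 (not isolated)
Conditions: s-BuLi, TMEDA, THF, –78 °C; then I2, –78 → 0 °C
Reagents that add atoms: iodine (II)
Why: Directed ortho-metalation works because C7–H is the only ring hydrogen next to an oxygen, so lithiation and iodine quench are regiospecific, and the vinyl group (no allylic hydrogen) is inert at –78 °C.

Step 4
Reactants: 8 (1-(2,4-dihydroxyphenyl)ethan-1-one, 2,4-dihydroxyacetophenone)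
Product: 9 enaminone (2E)-1-(2,4-dihydroxyphenyl)-3-(dimethylamino)prop-2-en-1-one
Conditions: DMF-DMA (1.5 equiv), THF, 65 °C
Reagents that add atoms: N,N-dimethylformamide dimethyl acetal (COC(OC)N(C)C)
Why: Condensation of the acetyl methyl group with the formamide acetal (enaminone formation) gives the E vinylogous amide, and the moderate temperature leaves both phenols unmethylated.

Step 5
Reactants: 7 (aryl iodide); 9 (enaminone, 1.5 equiv)
Product: 11 protected isoflavone 7-hydroxy-3-[7-methoxy-2,2-dimethyl-6-(2-methylbut-3-en-2-yl)-1,3-benzodioxol-4-yl]-4H-chromen-4-one, via α-aryl enaminone 10 (not isolated)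
Conditions: Pd(OAc)2 (5 mol %), Xantphos (6 mol %), K3PO4 (3 equiv), 1,4-dioxane/DMF (4:1), 90 °C
Reagents that add atoms: none
Why: Proposed new method: zerovalent palladium inserts into the C–I bond of 7, the potassium phenoxide of 9 replaces iodide on divalent palladium so that the aryl group is held next to the nucleophilic α-carbon of the vinylogous amide, C-palladation there through a six-membered O,C-palladacycle and C–C reductive elimination give α-aryl enaminone 10, and its ortho phenoxide then adds to the aminovinyl carbon and expels Me2NH (addition–elimination), which forms the O1–C2 bond and closes ring C; the closest known reactions are palladium-catalysed α-arylation of ketones and of cyclic enaminones with aryl halides, phenoxide-directed palladium arylation of 2-arylphenols, and the spontaneous ring closure of 2-aryl enaminones in the deoxybenzoin synthesis of isoflavones.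

Step 6
Reactants: 11 (protected isoflavone)
Product: 12 target 3-[2,3-dihydroxy-4-methoxy-5-(2-methylbut-3-en-2-yl)phenyl]-7-hydroxy-4H-chromen-4-one
Conditions: TFA/H2O (4:1), 0 → 20 °C, N2
Reagents that add atoms: none
Why: Acid-catalysed ketal hydrolysis frees the catechol, while the monosubstituted alkene on a quaternary carbon, the aryl methyl ether and the chromone should tolerate brief aqueous TFA at or below room temperature.

**Compound list**

1 | 2,2-dimethyl-1,3-benzodioxol-4-ol | CC1(C)Oc2cccc(O)c2O1 | starting material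
2 | 1-bromo-3-methylbut-2-ene (prenyl bromide) | CC(C)=CCBr | starting material
3 | 2,2-dimethyl-4-[(3-methylbut-2-en-1-yl)oxy]-1,3-benzodioxole | CC(C)=CCOc1cccc2OC(C)(C)Oc12 | intermediate
4 | 2,2-dimethyl-5-(2-methylbut-3-en-2-yl)-1,3-benzodioxol-4-ol (not isolated) | C=CC(C)(C)c1ccc2OC(C)(C)Oc2c1O | intermediate
5 | 4-methoxy-2,2-dimethyl-5-(2-methylbut-3-en-2-yl)-1,3-benzodioxole | C=CC(C)(C)c1ccc2OC(C)(C)Oc2c1OC | intermediate
6 | [7-methoxy-2,2-dimethyl-6-(2-methylbut-3-en-2-yl)-1,3-benzodioxol-4-yl]lithium (not isolated) | [Li]c1cc(C(C)(C)C=C)c(OC)c2OC(C)(C)Oc12 | intermediate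
7 | 7-iodo-4-methoxy-2,2-dimethyl-5-(2-methylbut-3-en-2-yl)-1,3-benzodioxole | C=CC(C)(C)c1cc(I)c2OC(C)(C)Oc2c1OC | intermediate
8 | 1-(2,4-dihydroxyphenyl)ethan-1-one | CC(=O)c1ccc(O)cc1O | starting material
9 | (2E)-1-(2,4-dihydroxyphenyl)-3-(dimethylamino)prop-2-en-1-one | CN(C)/C=C/C(=O)c1ccc(O)cc1O | intermediate
10 | 1-(2,4-dihydroxyphenyl)-3-(dimethylamino)-2-[7-methoxy-2,2-dimethyl-6-(2-methylbut-3-en-2-yl)-1,3-benzodioxol-4-yl]prop-2-en-1-one (not isolated; alkene geometry not defined, no stereocentre) | CN(C)C=C(C(=O)c1ccc(O)cc1O)c1cc(C(C)(C)C=C)c(OC)c2OC(C)(C)Oc12 | intermediate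
11 | 7-hydroxy-3-[7-methoxy-2,2-dimethyl-6-(2-methylbut-3-en-2-yl)-1,3-benzodioxol-4-yl]-4H-chromen-4-one | C=CC(C)(C)c1cc(-c2coc3cc(O)ccc3c2=O)c2OC(C)(C)Oc2c1OC | intermediate
12 | 3-[2,3-dihydroxy-4-methoxy-5-(2-methylbut-3-en-2-yl)phenyl]-7-hydroxy-4H-chromen-4-one (achiral) | C=CC(C)(C)c1cc(-c2coc3cc(O)ccc3c2=O)c(O)c(O)c1OC | target

**Step count and risks**

Total step count: 6. Longest linear sequence: 5 (steps 1, 2, 3, 5, 6).

The three steps most likely to fail:

Step 5 (the proposed new arylative oxa-annulation). The free 4-phenoxide of 9 may be O-arylated, the arylpalladium may undergo Heck reaction at the vinyl group or arylate the β-carbon (flavone regiochemistry), and 9 may close to 7-hydroxychromone before it is arylated. The fallback uses known chemistry, sets out from 5 and 9, and comes back at 11. Compound 5 is lithiated as in step 3 (aryllithium 6) and quenched with 2-isopropoxy-4,4,5,5-tetramethyl-1,3,2-dioxaborolane to give the pinacol boronate 2-[7-methoxy-2,2-dimethyl-6-(2-methylbut-3-en-2-yl)-1,3-benzodioxol-4-yl]-4,4,5,5-tetramethyl-1,3,2-dioxaborolane F1. Enaminone 9 is treated with I2 in MeOH at 20 °C, which closes ring C by iodocyclisation with loss of Me2NH and gives 7-hydroxy-3-iodo-4H-chromen-4-one F2. Suzuki–Miyaura coupling of F1 with F2 (Pd(PPh3)4, K2CO3, DME/H2O, 80 °C) then gives 11.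

Step 2 (one-pot Claisen rearrangement and methylation). Phenol 4 can cyclise onto its own alkene to a dihydrobenzofuran or undergo the abnormal Claisen shift at 195 °C, and the hindered phenol may methylate slowly. The fallback replaces the sigmatropic shift by a cross-coupling, sets out from 1, and comes back at 5. Ortho-selective bromination of 1 (NBS, cat. i-Pr2NH, CH2Cl2, 0 °C) gives 5-bromo-2,2-dimethyl-1,3-benzodioxol-4-ol F3. Methylation (MeI, K2CO3, acetone) gives 5-bromo-4-methoxy-2,2-dimethyl-1,3-benzodioxole F4. A γ-selective Suzuki–Miyaura coupling of F4 with 3-methylbut-2-en-1-ylboronic acid pinacol ester (Pd(OAc)2 with a bulky biaryl dialkylphosphine, K3PO4, THF/H2O, 40 °C) attaches the tertiary allyl carbon to the ring and gives 5.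

Step 6 (ketal hydrolysis on the finished skeleton). Acid strong enough to open the dioxole may protonate the alkene (aryl or methoxy participation), and the free catechol is air-sensitive. The fallback moves the ketal cleavage to an early, simple intermediate and ends with a much milder deprotection; it sets out from 7 and comes back at 12. BCl3 (CH2Cl2, –78 °C, then aqueous work-up) opens the ketal of 7 to give 3-iodo-6-methoxy-5-(2-methylbut-3-en-2-yl)benzene-1,2-diol F5. MOMCl with i-Pr2NEt gives 1-iodo-4-methoxy-2,3-bis(methoxymethoxy)-5-(2-methylbut-3-en-2-yl)benzene F6. Annulation of F6 with 9 under the conditions of step 5 passes through the non-isolated 1-(2,4-dihydroxyphenyl)-3-(dimethylamino)-2-[4-methoxy-2,3-bis(methoxymethoxy)-5-(2-methylbut-3-en-2-yl)phenyl]prop-2-en-1-one F7 and gives 7-hydroxy-3-[4-methoxy-2,3-bis(methoxymethoxy)-5-(2-methylbut-3-en-2-yl)phenyl]-4H-chromen-4-one F8. HCl (0.5 M) in MeOH at 40 °C removes both methoxymethyl groups and gives 12.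

**Further compounds**

F1 | step 5 | 2-[7-methoxy-2,2-dimethyl-6-(2-methylbut-3-en-2-yl)-1,3-benzodioxol-4-yl]-4,4,5,5-tetramethyl-1,3,2-dioxaborolane | C=CC(C)(C)c1cc(B2OC(C)(C)C(C)(C)O2)c2OC(C)(C)Oc2c1OC
F2 | step 5 | 7-hydroxy-3-iodo-4H-chromen-4-one | O=c1c(I)coc2cc(O)ccc12
F3 | step 2 | 5-bromo-2,2-dimethyl-1,3-benzodioxol-4-ol | CC1(C)Oc2ccc(Br)c(O)c2O1
F4 | step 2 | 5-bromo-4-methoxy-2,2-dimethyl-1,3-benzodioxole | COc1c(Br)ccc2OC(C)(C)Oc12
F5 | step 6 | 3-iodo-6-methoxy-5-(2-methylbut-3-en-2-yl)benzene-1,2-diol | C=CC(C)(C)c1cc(I)c(O)c(O)c1OC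
F6 | step 6 | 1-iodo-4-methoxy-2,3-bis(methoxymethoxy)-5-(2-methylbut-3-en-2-yl)benzene | C=CC(C)(C)c1cc(I)c(OCOC)c(OCOC)c1OC
F7 | step 6 | 1-(2,4-dihydroxyphenyl)-3-(dimethylamino)-2-[4-methoxy-2,3-bis(methoxymethoxy)-5-(2-methylbut-3-en-2-yl)phenyl]prop-2-en-1-one | CN(C)C=C(C(=O)c1ccc(O)cc1O)c1cc(C(C)(C)C=C)c(OC)c(OCOC)c1OCOC
F8 | step 6 | 7-hydroxy-3-[4-methoxy-2,3-bis(methoxymethoxy)-5-(2-methylbut-3-en-2-yl)phenyl]-4H-chromen-4-one | C=CC(C)(C)c1cc(-c2coc3cc(O)ccc3c2=O)c(OCOC)c(OCOC)c1OC
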